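**Retrosynthetic overview**

1. The target is read as a 4→8-linked flavan trimer. Both interflavan C4–C8 bonds are disconnected (aryllithium plus flavan-4-one, then ionic deoxygenation that leaves the new aryl group cis to the 3-oxygen), and the C4 hydroxyl of the terminal unit comes from a late benzylic oxidation.
2. The upper and lower units (both 2S) derive from one building block, the cis-3-benzyloxyflavan-4-one 18. It is assembled in one flask from a glycolyl oxazolidinone, 4-(benzyloxy)benzaldehyde and 3,5-bis(benzyloxy)benzyne: the aldol makes C2–C3, the aldolate oxygen adds to the aryne (O1–C8a), and the aryl anion closes ring C on the acyl carbon (C4a–C4).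
3. Enabling feature: in ring C, O1–C2 is the C=O of an aldehyde and C3–C4 is a glycolate unit. C8a and C4a are neighbouring carbons of ring A with the C5 oxygen beside C4a, i.e. a 3-alkoxyaryne that takes the oxygen at its distal carbon (C8a) and the acyl carbon at the carbon next to the alkoxy group (C4a).
4. The middle unit (2R,3R, 2,3-cis) has the configuration of (−)-epiafzelechin and is taken from it: benzylation and a two-stage C4 oxidation give the enantiomeric cis ketone 26.
5. Ring order: ring C of 18 (ring A enters as the aryne, ring B with the aldehyde), used first as the lower unit after deoxygenation; the rings of the middle unit come intact from the chiral pool; 18 again as the upper unit. Coupling runs lower→middle→upper, then C4 hydroxylation and global debenzylation.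

Key step: step 5

Remark on the chemistry: the stereodescriptors are taken literally (upper and lower units 2S,3S, middle unit 2R,3R, all 2,3-cis; both interflavan bonds cis to the neighbouring 3-hydroxyl; terminal unit a 2,3-cis-3,4-trans flavan-3,4-diol), and (−)-epiafzelechin is assumed to be purchasable in the amount needed.

**Route**

Step 1
Reactants: 1 3,5-bis(benzyloxy)phenol
Product: 2 3,5-bis(benzyloxy)phenyl N-isopropylcarbamate
Conditions: i-PrNCO, Et3N (cat.), CH2Cl2, rt
Reagents that add atoms: isopropyl isocyanate, CC(C)N=C=O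
Why: Carbamoylation of the phenol by addition to the isocyanate installs a group that directs ortho-metalation and can later be removed under mild base.

Step 2
Reactants: 2 3,5-bis(benzyloxy)phenyl N-isopropylcarbamate
Product: 6 3,5-bis(benzyloxy)-2-(trimethylsilyl)phenyl N-isopropylcarbamate, via N-silyl carbamate 3 (not isolated), via aryllithium 4 (not isolated), via silylated N-silyl carbamate 5 (not isolated)
Conditions: TBSOTf, TMEDA, Et2O, 0 °C to rt; n-BuLi, TMEDA, −78 °C; Me3SiCl, −78 °C to rt; aq. NaHSO4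
Reagents that add atoms: chlorotrimethylsilane, C[Si](C)(C)Cl
Why: Directed ortho-metalation: after transient N-silylation the carbamate and the neighbouring benzyloxy group jointly direct lithiation to C2 (C2 and C6 are equivalent), the aryllithium is C-silylated and the N-silyl group is lost on acidic work-up.

Step 3
Reactants: 6 3,5-bis(benzyloxy)-2-(trimethylsilyl)phenyl N-isopropylcarbamate
Product: 8 3,5-bis(benzyloxy)-2-(trimethylsilyl)phenyl trifluoromethanesulfonate, via phenol 7 (not isolated)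
Conditions: DBU, Et2NH, MeCN, 40 °C; then PhNTf2, rt
Reagents that add atoms: N-phenylbis(trifluoromethanesulfonimide), O=S(=O)(N(c1ccccc1)S(=O)(=O)C(F)(F)F)C(F)(F)F
Why: Base-induced elimination of the secondary carbamate (the isocyanate is captured by Et2NH as a urea) frees the phenoxide, which is triflated in the same flask to give the ortho-silylaryl triflate, the standard fluoride-triggered aryne precursor.

Step 4
Reactants: 9 (R)-4-benzyloxazolidin-2-one; 10 (benzyloxy)acetyl chloride
Product: 12 (R)-4-benzyl-3-[(benzyloxy)acetyl]oxazolidin-2-one, via lithium amide 11 (not isolated)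
Conditions: n-BuLi, THF, −78 °C; then 10, −78 to 0 °C
Reagents that add atoms: none
Why: N-acylation of the lithiated oxazolidinone by the acid chloride gives the glycolyl imide without touching the stereocentre of the auxiliary.

Step 5
Reactants: 12 (R)-4-benzyl-3-[(benzyloxy)acetyl]oxazolidin-2-one; 13 4-(benzyloxy)benzaldehyde; 8 3,5-bis(benzyloxy)-2-(trimethylsilyl)phenyl trifluoromethanesulfonate
Product: 18 (2S,3R)-3,5,7-tris(benzyloxy)-2-[4-(benzyloxy)phenyl]chroman-4-one (2,3-cis), via lithium enolate 14 (not isolated), via boron enolate 15 (not isolated), via boron aldolate 16 (not isolated), via aryne 17 (not isolated)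
Conditions: LiN(SiMe3)2, toluene, −78 °C; Bu2BOTf, −78 to 0 °C; 13, −78 to 0 °C; volatiles removed in vacuo at 0 °C; then 8 (2 equiv), KF (excess), 18-crown-6, THF, −20 °C to rt; pH 7 buffer
Reagents that add atoms: none
Why: Proposed new method: the amine-free (Z)-dibutylboron enolate 15 adds to aldehyde 13 through the closed chair transition state of the Evans syn-aldol (forming C2–C3), so the (R)-benzyl auxiliary fixes C2 as S and places the glycolate oxygen on C3 syn to the new C2 oxygen, which is the 2,3-cis relationship of ring C. Fluoride then does two jobs: it converts the boron aldolate 16 into a nucleophilic fluoroborate-bound alkoxide and it releases aryne 17 from 8; the alkoxide oxygen adds to the aryne (forming O1–C8a) and the aryl anion so generated on C4a attacks the imide carbonyl in a 6-exo-trig acyl substitution that closes ring C (C4a–C4) and expels the oxazolidinone. The closest known reaction types are the boron-mediated glycolate aldol of N-acyl oxazolidinones and the aryne annulation of salicylate esters to xanthones (O-arylation followed by acyl capture of the aryl anion); what is new is their union in one flask and the use of an aliphatic aldolate as the oxygen nucleophile. The step needs the oxygen at the aryne carbon remote from the flanking benzyloxy group: the inductive effect of this 3-alkoxy substituent makes the distal carbon the electrophilic one and stabilises the carbanion on the carbon next to it, which gives exactly the C8a(O)/C4a(C) pattern, and the second benzyloxy group, meta to the attacked carbon, does not alter this. It also needs the aryl anion to reach the carbonyl before it is protonated, which is why the enolate is made with LiN(SiMe3)2, its conjugate acid HN(SiMe3)2 is stripped off with the toluene before THF and fluoride are added, and no ammonium salt is present; low temperature and an excess of 8 are meant to outrun retro-aldol cleavage and C3 epimerisation of the base-sensitive cis ketone.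

Step 6
Reactants: 18 (2S,3R)-3,5,7-tris(benzyloxy)-2-[4-(benzyloxy)phenyl]chroman-4-one
Product: 19 (2S,3S,4S)-3,5,7-tris(benzyloxy)-2-[4-(benzyloxy)phenyl]chroman-4-ol (all-cis)
Conditions: NaBH4, CeCl3·7H2O, THF/MeOH, −40 to 0 °C
Reagents that add atoms: none
Why: Carbonyl reduction in which hydride is expected to add anti to the axial C3 benzyloxy group (all-cis alcohol), although the C4 configuration is of no consequence because this oxygen is removed in step 7.

Step 7
Reactants: 19 (2S,3S,4S)-3,5,7-tris(benzyloxy)-2-[4-(benzyloxy)phenyl]chroman-4-ol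
Product: 20 (2S,3S)-3,5,7-tris(benzyloxy)-2-[4-(benzyloxy)phenyl]chroman (2,3-cis)
Conditions: Et3SiH (excess), CF3CO2H, CH2Cl2, −40 to 0 °C
Reagents that add atoms: none
Why: Ionic hydrogenation: the benzylic alcohol ionises to a cation stabilised by the three ring A oxygens and is reduced by the silane (used in excess to outpace self-condensation), leaving C2 and C3 untouched.

Step 8
Reactants: 20 (2S,3S)-3,5,7-tris(benzyloxy)-2-[4-(benzyloxy)phenyl]chroman
Product: 21 (2S,3S)-3,5,7-tris(benzyloxy)-2-[4-(benzyloxy)phenyl]-8-bromochroman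
Conditions: NBS, CH2Cl2, −78 °C to rt
Reagents that add atoms: N-bromosuccinimide, O=C1CCC(=O)N1Br
Why: Electrophilic aromatic bromination, which in 5,7-dialkoxyflavans goes to C8 (flanked by O1 and one benzyloxy group) in preference to C6 (flanked by two benzyloxy groups).

Step 9
Reactants: 22 (−)-epiafzelechin, (2R,3R)-2-(4-hydroxyphenyl)chroman-3,5,7-triol
Product: 23 (2R,3R)-5,7-bis(benzyloxy)-2-[4-(benzyloxy)phenyl]chroman-3-ol
Conditions: BnBr (3.3 equiv), K2CO3, DMF, 0 °C to rt, under N2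
Reagents that add atoms: benzyl bromide, BrCc1ccccc1
Why: Williamson etherification of the three phenoxides under mild carbonate base should leave the less acidic secondary 3-hydroxyl free and touch neither stereocentre.

Step 10
Reactants: 23 (2R,3R)-5,7-bis(benzyloxy)-2-[4-(benzyloxy)phenyl]chroman-3-ol
Product: 24 (2R,3R)-3,5,7-tris(benzyloxy)-2-[4-(benzyloxy)phenyl]chroman (2,3-cis)
Conditions: NaH, BnBr, Bu4NI (cat.), THF, 0 °C to rt
Reagents that add atoms: benzyl bromide, BrCc1ccccc1
Why: Williamson etherification of the secondary alkoxide formed with NaH, which with all phenols already capped should not disturb C2 or C3.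

Step 11
Reactants: 24 (2R,3R)-3,5,7-tris(benzyloxy)-2-[4-(benzyloxy)phenyl]chroman
Product: 25 (2R,3R,4S)-3,5,7-tris(benzyloxy)-2-[4-(benzyloxy)phenyl]chroman-4-ol (2,3-cis-3,4-trans)
Conditions: DDQ, CH2Cl2/H2O, rt
Reagents that add atoms: water, O
Why: DDQ benzylic oxidation: hydride is abstracted from C4, activated by the ring A oxygens, and water captures the cation anti to the 3-benzyloxy and 2-aryl groups, the C4 configuration being lost again in step 12.

Step 12
Reactants: 25 (2R,3R,4S)-3,5,7-tris(benzyloxy)-2-[4-(benzyloxy)phenyl]chroman-4-ol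
Product: 26 (2R,3S)-3,5,7-tris(benzyloxy)-2-[4-(benzyloxy)phenyl]chroman-4-one (2,3-cis)
Conditions: Dess–Martin periodinane, NaHCO3, CH2Cl2, 0 °C to rt
Reagents that add atoms: none
Why: Dess–Martin oxidation of the secondary benzylic alcohol under buffered, non-basic conditions should give the ketone without epimerising the cis-configured C3.

Step 13
Reactants: 21 (2S,3S)-3,5,7-tris(benzyloxy)-2-[4-(benzyloxy)phenyl]-8-bromochroman; 26 (2R,3S)-3,5,7-tris(benzyloxy)-2-[4-(benzyloxy)phenyl]chroman-4-one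
Product: 28 dimer carbinol (4-hydroxy middle unit bonded at C4 to C8 of the lower unit), via aryllithium 27 (not isolated)
Conditions: t-BuLi (2 equiv), THF, −78 °C; then 26, −78 to 0 °C; aq. NH4Cl
Reagents that add atoms: none
Why: Bromine–lithium exchange followed by 1,2-addition of the aryllithium to the flavan-4-one forms the middle C4–lower C8 bond, with attack expected anti to the cis 2-aryl and 3-benzyloxy groups, though the carbinol configuration is erased in step 14.

Step 14
Reactants: 28 dimer carbinol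
Product: 29 octa-O-benzyl dimer (middle unit 2R,3R with the C4 aryl cis to the 3-benzyloxy and 2-aryl groups; lower unit 2S,3S)
Conditions: Bu3SnH, CF3CO2H, CH2Cl2, 0 °C
Reagents that add atoms: none
Why: Ionic deoxygenation of the tertiary, doubly benzylic alcohol: the planar C4 cation takes hydride from the face opposite the 2-aryl and 3-benzyloxy groups, so the C8-linked aryl group ends cis to both (2,3-cis-3,4-cis middle unit).

Step 15
Reactants: 29 octa-O-benzyl dimer
Product: 30 bromo dimer (bromine on C8 of the middle unit)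
Conditions: NBS, CH2Cl2, −78 to 0 °C
Reagents that add atoms: N-bromosuccinimide, O=C1CCC(=O)N1Br
Why: Electrophilic bromination at the only free C8-type position, since C8 of the lower unit is substituted and both C6 positions lie between two benzyloxy groups and should react more slowly.

Step 16
Reactants: 30 bromo dimer; 18 (2S,3R)-3,5,7-tris(benzyloxy)-2-[4-(benzyloxy)phenyl]chroman-4-one
Product: 32 trimer carbinol (4-hydroxy upper unit bonded at C4 to C8 of the middle unit), via lithio dimer 31 (not isolated)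
Conditions: t-BuLi (2 equiv), THF, −78 °C; then 18, −78 to 0 °C; aq. NH4Cl
Reagents that add atoms: none
Why: The same bromine–lithium exchange and aryllithium addition to a flavan-4-one forms the upper C4–middle C8 bond, the configuration of the new carbinol again being erased in the next step.

Step 17
Reactants: 32 trimer carbinol
Product: 33 dodeca-O-benzyl trimer with a 4-deoxy lower unit (upper 2S,3S all-cis; middle 2R,3R all-cis; lower 2S,3S)
Conditions: Bu3SnH, CF3CO2H, CH2Cl2, 0 °C
Reagents that add atoms: none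
Why: Ionic deoxygenation as in step 14, hydride adding to the upper C4 cation anti to the 2-aryl and 3-benzyloxy groups so that the interflavan bond ends cis to both.

Step 18
Reactants: 33 dodeca-O-benzyl trimer with a 4-deoxy lower unit
Product: 34 dodeca-O-benzyl trimer with a free 4-hydroxyl on the lower unit (lower unit 2S,3S,4R; 3,4-trans)
Conditions: DDQ, CH2Cl2/H2O, rt
Reagents that add atoms: water, O
Why: DDQ benzylic oxidation: hydride is abstracted from the only benzylic methylene (C4 of the terminal unit, activated by the ring A oxygens) and water captures the cation anti to the 3-benzyloxy and 2-aryl groups, which gives the 3,4-trans alcohol.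

Step 19
Reactants: 34 dodeca-O-benzyl trimer with a free 4-hydroxyl on the lower unit
Product: 35 CNP0159291.1
Conditions: H2 (1 atm), Pd(OH)2/C, THF/MeOH/H2O, rt
Reagents that add atoms: none
Why: Hydrogenolysis of the twelve benzyl ethers under neutral conditions, stopped at complete debenzylation so that the benzylic C4 hydroxyl and the interflavan bonds survive, touches no stereocentre.

**Compound list**

1 | 3,5-bis(benzyloxy)phenol | Oc1cc(OCc2ccccc2)cc(OCc2ccccc2)c1 | starting material
2 | 3,5-bis(benzyloxy)phenyl N-isopropylcarbamate | CC(C)NC(=O)Oc1cc(OCc2ccccc2)cc(OCc2ccccc2)c1 | intermediate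
3 | 3,5-bis(benzyloxy)phenyl N-isopropyl-N-(tert-butyldimethylsilyl)carbamate | CC(C)N(C(=O)Oc1cc(OCc2ccccc2)cc(OCc2ccccc2)c1)[Si](C)(C)C(C)(C)C | intermediate
4 | 2-lithio derivative of 3 | CC(C)N(C(=O)Oc1cc(OCc2ccccc2)cc(OCc2ccccc2)c1[Li])[Si](C)(C)C(C)(C)C | intermediate
5 | 3,5-bis(benzyloxy)-2-(trimethylsilyl)phenyl N-isopropyl-N-(tert-butyldimethylsilyl)carbamate | CC(C)N(C(=O)Oc1cc(OCc2ccccc2)cc(OCc2ccccc2)c1[Si](C)(C)C)[Si](C)(C)C(C)(C)C | intermediate
6 | 3,5-bis(benzyloxy)-2-(trimethylsilyl)phenyl N-isopropylcarbamate | CC(C)NC(=O)Oc1cc(OCc2ccccc2)cc(OCc2ccccc2)c1[Si](C)(C)C | intermediate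
7 | 3,5-bis(benzyloxy)-2-(trimethylsilyl)phenol | Oc1cc(OCc2ccccc2)cc(OCc2ccccc2)c1[Si](C)(C)C | intermediate
8 | 3,5-bis(benzyloxy)-2-(trimethylsilyl)phenyl trifluoromethanesulfonate | C[Si](C)(C)c1c(OS(=O)(=O)C(F)(F)F)cc(OCc2ccccc2)cc1OCc1ccccc1 | intermediate
9 | (R)-4-benzyloxazolidin-2-one | O=C1N[C@H](Cc2ccccc2)CO1 | starting material
10 | (benzyloxy)acetyl chloride | O=C(Cl)COCc1ccccc1 | starting material
11 | N-lithio-(R)-4-benzyloxazolidin-2-one | [Li]N1C(=O)OC[C@H]1Cc1ccccc1 | intermediate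
12 | (R)-4-benzyl-3-[(benzyloxy)acetyl]oxazolidin-2-one | O=C(COCc1ccccc1)N1C(=O)OC[C@H]1Cc1ccccc1 | intermediate
13 | 4-(benzyloxy)benzaldehyde | O=Cc1ccc(OCc2ccccc2)cc1 | starting material
14 | (Z)-lithium enolate of 12 | [Li]O/C(=C\OCc1ccccc1)N1C(=O)OC[C@H]1Cc1ccccc1 | intermediate
15 | (Z)-dibutylboron enolate of 12 | CCCCB(CCCC)O/C(=C\OCc1ccccc1)N1C(=O)OC[C@H]1Cc1ccccc1 | intermediate
16 | (R)-4-benzyl-3-[(2R,3S)-2-(benzyloxy)-3-[4-(benzyloxy)phenyl]-3-(dibutylboryloxy)propanoyl]oxazolidin-2-one | O=C(N1C(=O)OC[C@H]1Cc1ccccc1)[C@H](OCc1ccccc1)[C@@H](OB(CCCC)CCCC)c1ccc(OCc2ccccc2)cc1 | intermediate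
17 | 3,5-bis(benzyloxy)benzyne (1,2-didehydro-3,5-bis(benzyloxy)benzene) | C1#CC(OCc2ccccc2)=CC(OCc2ccccc2)=C1 | intermediate
18 | (2S,3R)-3,5,7-tris(benzyloxy)-2-[4-(benzyloxy)phenyl]chroman-4-one (2,3-cis) | O=C1c2c(OCc3ccccc3)cc(OCc3ccccc3)cc2O[C@@H](c2ccc(OCc3ccccc3)cc2)[C@H]1OCc1ccccc1 | intermediate
19 | (2S,3S,4S)-3,5,7-tris(benzyloxy)-2-[4-(benzyloxy)phenyl]chroman-4-ol (all-cis) | O[C@H]1c2c(OCc3ccccc3)cc(OCc3ccccc3)cc2O[C@@H](c2ccc(OCc3ccccc3)cc2)[C@H]1OCc1ccccc1 | intermediate
20 | (2S,3S)-3,5,7-tris(benzyloxy)-2-[4-(benzyloxy)phenyl]chroman (2,3-cis) | C1c2c(OCc3ccccc3)cc(OCc3ccccc3)cc2O[C@@H](c2ccc(OCc3ccccc3)cc2)[C@H]1OCc1ccccc1 | intermediate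
21 | (2S,3S)-3,5,7-tris(benzyloxy)-2-[4-(benzyloxy)phenyl]-8-bromochroman | C1c2c(OCc3ccccc3)cc(OCc3ccccc3)c(Br)c2O[C@@H](c2ccc(OCc3ccccc3)cc2)[C@H]1OCc1ccccc1 | intermediate
22 | (−)-epiafzelechin, (2R,3R)-2-(4-hydroxyphenyl)chroman-3,5,7-triol (2,3-cis) | C1c2c(O)cc(O)cc2O[C@H](c2ccc(O)cc2)[C@@H]1O | starting material
23 | (2R,3R)-5,7-bis(benzyloxy)-2-[4-(benzyloxy)phenyl]chroman-3-ol | C1c2c(OCc3ccccc3)cc(OCc3ccccc3)cc2O[C@H](c2ccc(OCc3ccccc3)cc2)[C@@H]1O | intermediate
24 | (2R,3R)-3,5,7-tris(benzyloxy)-2-[4-(benzyloxy)phenyl]chroman (2,3-cis) | C1c2c(OCc3ccccc3)cc(OCc3ccccc3)cc2O[C@H](c2ccc(OCc3ccccc3)cc2)[C@@H]1OCc1ccccc1 | intermediate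
25 | (2R,3R,4S)-3,5,7-tris(benzyloxy)-2-[4-(benzyloxy)phenyl]chroman-4-ol (2,3-cis-3,4-trans) | O[C@H]1c2c(OCc3ccccc3)cc(OCc3ccccc3)cc2O[C@H](c2ccc(OCc3ccccc3)cc2)[C@@H]1OCc1ccccc1 | intermediate
26 | (2R,3S)-3,5,7-tris(benzyloxy)-2-[4-(benzyloxy)phenyl]chroman-4-one (2,3-cis) | O=C1c2c(OCc3ccccc3)cc(OCc3ccccc3)cc2O[C@H](c2ccc(OCc3ccccc3)cc2)[C@@H]1OCc1ccccc1 | intermediate
27 | 8-lithio derivative of 20 | C1c2c(OCc3ccccc3)cc(OCc3ccccc3)c([Li])c2O[C@@H](c2ccc(OCc3ccccc3)cc2)[C@H]1OCc1ccccc1 | intermediate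
28 | dimer carbinol: middle unit 2R with cis 2-aryl and 3-benzyloxy groups and a C4 hydroxyl cis to the 3-benzyloxy group, bonded at C4 to C8 of the lower unit (20) | c1ccccc1COc1ccc([C@H]2Oc3c(c(OCc5ccccc5)cc(OCc5ccccc5)c3)[C@](O)(c3c(OCc5ccccc5)cc(OCc5ccccc5)c4c3O[C@@H](c3ccc(OCc5ccccc5)cc3)[C@@H](OCc5ccccc5)C4)[C@H]2OCc5ccccc5)cc1 | intermediate
29 | octa-O-benzyl dimer: middle unit (2R,3R) with 2-aryl, 3-benzyloxy and C4 aryl all cis, bonded at C4 to C8 of the (2S,3S) lower unit | c1ccccc1COc1ccc([C@H]2Oc3c(c(OCc5ccccc5)cc(OCc5ccccc5)c3)[C@@H](c3c(OCc5ccccc5)cc(OCc5ccccc5)c4c3O[C@@H](c3ccc(OCc5ccccc5)cc3)[C@@H](OCc5ccccc5)C4)[C@H]2OCc5ccccc5)cc1 | intermediate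
30 | bromo dimer: 29 with bromine on C8 of the middle unit | c1ccccc1COc1ccc([C@H]2Oc3c(c(OCc5ccccc5)cc(OCc5ccccc5)c3Br)[C@@H](c3c(OCc5ccccc5)cc(OCc5ccccc5)c4c3O[C@@H](c3ccc(OCc5ccccc5)cc3)[C@@H](OCc5ccccc5)C4)[C@H]2OCc5ccccc5)cc1 | intermediate
31 | lithio dimer: 29 with lithium on C8 of the middle unit | c1ccccc1COc1ccc([C@H]2Oc3c(c(OCc5ccccc5)cc(OCc5ccccc5)c3[Li])[C@@H](c3c(OCc5ccccc5)cc(OCc5ccccc5)c4c3O[C@@H](c3ccc(OCc5ccccc5)cc3)[C@@H](OCc5ccccc5)C4)[C@H]2OCc5ccccc5)cc1 | intermediate
32 | trimer carbinol: upper unit 2S with cis 2-aryl and 3-benzyloxy groups and a C4 hydroxyl cis to the 3-benzyloxy group, bonded at C4 to C8 of the middle unit of 29 | c1ccccc1COc1ccc([C@H]2Oc3c(c(OCc5ccccc5)cc(OCc5ccccc5)c3[C@]3(O)c4c(OCc5ccccc5)cc(OCc5ccccc5)cc4O[C@@H](c4ccc(OCc5ccccc5)cc4)[C@H]3OCc5ccccc5)[C@@H](c3c(OCc5ccccc5)cc(OCc5ccccc5)c4c3O[C@@H](c3ccc(OCc5ccccc5)cc3)[C@@H](OCc5ccccc5)C4)[C@H]2OCc5ccccc5)cc1 | intermediate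
33 | dodeca-O-benzyl trimer with a 4-deoxy lower unit: upper (2S,3S) all-cis, middle (2R,3R) all-cis, lower (2S,3S) | c1ccccc1COc1ccc([C@H]2Oc3c(c(OCc5ccccc5)cc(OCc5ccccc5)c3[C@H]3c4c(OCc5ccccc5)cc(OCc5ccccc5)cc4O[C@@H](c4ccc(OCc5ccccc5)cc4)[C@H]3OCc5ccccc5)[C@@H](c3c(OCc5ccccc5)cc(OCc5ccccc5)c4c3O[C@@H](c3ccc(OCc5ccccc5)cc3)[C@@H](OCc5ccccc5)C4)[C@H]2OCc5ccccc5)cc1 | intermediate
34 | dodeca-O-benzyl trimer with a free 4-hydroxyl on the lower unit (lower unit 2S,3S,4R; 3,4-trans) | c1ccccc1COc1ccc([C@H]2Oc3c(c(OCc5ccccc5)cc(OCc5ccccc5)c3[C@H]3c4c(OCc5ccccc5)cc(OCc5ccccc5)cc4O[C@@H](c4ccc(OCc5ccccc5)cc4)[C@H]3OCc5ccccc5)[C@@H](c3c(OCc5ccccc5)cc(OCc5ccccc5)c4c3O[C@@H](c3ccc(OCc5ccccc5)cc3)[C@@H](OCc5ccccc5)[C@@H]4O)[C@H]2OCc5ccccc5)cc1 | intermediate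
35 | CNP0159291.1: upper (2S,3S) flavan-3-ol unit, 4→8 middle (2R,3R) flavan-3-ol unit, 4→8 (2S,3S,4R)-flavan-3,4-diol unit; both interflavan bonds cis to the adjacent 3-hydroxyl | Oc1ccc([C@H]2Oc3c(c(O)cc(O)c3[C@H]3c4c(O)cc(O)cc4O[C@@H](c4ccc(O)cc4)[C@H]3O)[C@@H](c3c(O)cc(O)c4c3O[C@@H](c3ccc(O)cc3)[C@@H](O)[C@@H]4O)[C@H]2O)cc1 | target

**Summary**

Total step count: 19. Longest linear sequence: 14 steps (steps 1, 2, 3, 5, 6, 7, 8, 13, 14, 15, 16, 17, 18, 19).

**Steps most likely to fail**

Step 5. The fluoroborate-bound aldolate may revert by retro-aldol cleavage before it meets the aryne. The aryl anion may be protonated before it captures the acyl carbon, leaving an open aryl ether. The cis ketone may also epimerise at C3 in the basic fluoride medium. Fallback with known reactions only, setting out from 12 and 13 and returning at 18: the aldol is run conventionally (Bu2BOTf, Et3N, CH2Cl2, −78 to 0 °C, H2O2 work-up, through 15 and 16) and the syn-aldol adduct (R)-4-benzyl-3-[(2R,3S)-2-(benzyloxy)-3-[4-(benzyloxy)phenyl]-3-hydroxypropanoyl]oxazolidin-2-one F1 is isolated. Its hydroxyl is arylated by O–H insertion into aryne 17 generated from 8 (KF, 18-crown-6, THF), which tolerates the free hydroxyl and keeps the C2 configuration, to give the 3,5-bis(benzyloxy)phenyl ether (R)-4-benzyl-3-[(2R,3S)-2-(benzyloxy)-3-[4-(benzyloxy)phenyl]-3-[3,5-bis(benzyloxy)phenoxy]propanoyl]oxazolidin-2-one F2. LiOH/H2O2 removes the auxiliary to give the acid (2R,3S)-2-(benzyloxy)-3-[4-(benzyloxy)phenyl]-3-[3,5-bis(benzyloxy)phenoxy]propanoic acid F3. Intramolecular Friedel–Crafts acylation (trifluoroacetic anhydride, CH2Cl2, 0 °C) at either of the two equivalent positions ortho to the ether oxygen then closes ring C to 18.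

Step 15. Bromination of the dimer may lack site selectivity, because besides C8 of the middle unit the two C6 positions are open, and over-bromination may follow. Fallback, setting out from 24 and 21 and returning at 30: the bromine is placed on the monomer, where C8 selectivity is established. NBS (CH2Cl2, −78 °C to rt) should convert 24 into (2R,3R)-3,5,7-tris(benzyloxy)-2-[4-(benzyloxy)phenyl]-8-bromochroman F4. DDQ in wet CH2Cl2 should then give the 3,4-trans alcohol (2R,3R,4S)-3,5,7-tris(benzyloxy)-2-[4-(benzyloxy)phenyl]-8-bromochroman-4-ol F5, and Dess–Martin periodinane the ketone (2R,3S)-3,5,7-tris(benzyloxy)-2-[4-(benzyloxy)phenyl]-8-bromochroman-4-one F6. Aryllithium 27 (from 21, t-BuLi, THF, −78 °C) is added to F6 at −78 °C, where carbonyl addition should outrun aryl–aryl bromine–lithium exchange, to give the bromo dimer carbinol F7. Ionic deoxygenation (Bu3SnH, CF3CO2H, CH2Cl2, 0 °C, no radical initiator) then delivers 30 directly.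

Step 18. The new benzylic alcohol may be oxidised further to the ketone, the diarylmethine C4–H bonds of the upper and middle units may compete, and the free benzylic hydroxyl is then also exposed to hydrogenolytic loss in step 19. Fallback, setting out from 33 and returning at 35: the oxidation is driven on purpose to the ketone (DDQ in wet CH2Cl2, then Dess–Martin periodinane) to give the dodeca-O-benzyl trimer with a 4-oxo lower unit F8. Hydrogenolysis (H2, Pd(OH)2/C) removes the twelve benzyl groups while the ketone is inert, giving the free phenolic trimer with a 4-oxo lower unit F9. Hydroxyl-directed reduction with Me4NBH(OAc)3 (MeCN/AcOH, −20 °C), in which the free 3-hydroxyl delivers hydride to its own face of the carbonyl, should then give the 3,4-trans diol 35.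

**Further compounds**

F1 | step 5 | (R)-4-benzyl-3-[(2R,3S)-2-(benzyloxy)-3-[4-(benzyloxy)phenyl]-3-hydroxypropanoyl]oxazolidin-2-one | O=C(N1C(=O)OC[C@H]1Cc1ccccc1)[C@H](OCc1ccccc1)[C@@H](O)c1ccc(OCc2ccccc2)cc1
F2 | step 5 | (R)-4-benzyl-3-[(2R,3S)-2-(benzyloxy)-3-[4-(benzyloxy)phenyl]-3-[3,5-bis(benzyloxy)phenoxy]propanoyl]oxazolidin-2-one | O=C(N1C(=O)OC[C@H]1Cc1ccccc1)[C@H](OCc1ccccc1)[C@@H](Oc1cc(OCc2ccccc2)cc(OCc2ccccc2)c1)c1ccc(OCc2ccccc2)cc1
F3 | step 5 | (2R,3S)-2-(benzyloxy)-3-[4-(benzyloxy)phenyl]-3-[3,5-bis(benzyloxy)phenoxy]propanoic acid | OC(=O)[C@H](OCc1ccccc1)[C@@H](Oc1cc(OCc2ccccc2)cc(OCc2ccccc2)c1)c1ccc(OCc2ccccc2)cc1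
F4 | step 15 | (2R,3R)-3,5,7-tris(benzyloxy)-2-[4-(benzyloxy)phenyl]-8-bromochroman | C1c2c(OCc3ccccc3)cc(OCc3ccccc3)c(Br)c2O[C@H](c2ccc(OCc3ccccc3)cc2)[C@@H]1OCc1ccccc1
F5 | step 15 | (2R,3R,4S)-3,5,7-tris(benzyloxy)-2-[4-(benzyloxy)phenyl]-8-bromochroman-4-ol | O[C@H]1c2c(OCc3ccccc3)cc(OCc3ccccc3)c(Br)c2O[C@H](c2ccc(OCc3ccccc3)cc2)[C@@H]1OCc1ccccc1
F6 | step 15 | (2R,3S)-3,5,7-tris(benzyloxy)-2-[4-(benzyloxy)phenyl]-8-bromochroman-4-one | O=C1c2c(OCc3ccccc3)cc(OCc3ccccc3)c(Br)c2O[C@H](c2ccc(OCc3ccccc3)cc2)[C@@H]1OCc1ccccc1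
F7 | step 15 | bromo dimer carbinol: 28 with bromine on C8 of the middle unit | c1ccccc1COc1ccc([C@H]2Oc3c(c(OCc5ccccc5)cc(OCc5ccccc5)c3Br)[C@](O)(c3c(OCc5ccccc5)cc(OCc5ccccc5)c4c3O[C@@H](c3ccc(OCc5ccccc5)cc3)[C@@H](OCc5ccccc5)C4)[C@H]2OCc5ccccc5)cc1
F8 | step 18 | dodeca-O-benzyl trimer with a 4-oxo lower unit | c1ccccc1COc1ccc([C@H]2Oc3c(c(OCc5ccccc5)cc(OCc5ccccc5)c3[C@H]3c4c(OCc5ccccc5)cc(OCc5ccccc5)cc4O[C@@H](c4ccc(OCc5ccccc5)cc4)[C@H]3OCc5ccccc5)[C@@H](c3c(OCc5ccccc5)cc(OCc5ccccc5)c4c3O[C@@H](c3ccc(OCc5ccccc5)cc3)[C@@H](OCc5ccccc5)C4=O)[C@H]2OCc5ccccc5)cc1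
F9 | step 18 | free phenolic trimer with a 4-oxo lower unit | Oc1ccc([C@H]2Oc3c(c(O)cc(O)c3[C@H]3c4c(O)cc(O)cc4O[C@@H](c4ccc(O)cc4)[C@H]3O)[C@@H](c3c(O)cc(O)c4c3O[C@@H](c3ccc(O)cc3)[C@@H](O)C4=O)[C@H]2O)cc1
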